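# Synthesis proposal for CNP0274454.1: enone–cyclobutene photoadduct and cycloreversion to the germacradienone

## Analysis of the target

The target is a germacrane in which one oxygen bridges C5 and C10 of the ten-membered carbocycle C1–C10. This makes an 11-oxabicyclo[4.4.1]undecane of two oxepanes: ring A (O, C10, C9, C8, C7, C6, C5) and ring B (O, C10, C1, C2, C3, C4, C5). Ring A carries a trans-fused α-methylene-γ-butyrolactone across C7–C8 (C11, C12, C13) and an isovalerate on O9. Ring B carries the C4 methyl (C15), and the bridgehead C10 carries C14.

The six stereocentres are 4S, 5R, 7R, 8R, 9S and 10R. With faces named as in germacranolides (H-7 is α), C11 on C7 is β, the lactone oxygen on C8 is α, the ester oxygen on C9 is β, the bridge is β at C5 and C10 (C14 α), and C15 is β. The bridge couples C5 to C10, so four relationships are independent: C7/C8, C8/C9, C4/C5, and the placement of the C4–C5 pair relative to C7.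

The methylene lactone is a Michael acceptor and has to appear last. The isovalerate has acidic α-hydrogens and must not be present when the lactone enolate is made. The hard part is the fully substituted ether carbon C10 next to the acylated C9, inside a bridged medium ring.

The strategy rests on one feature: C1–C4 with C15 is 1-methylcyclobutene, and C5–C10 with C11–C14 is carvone oxidised at C8 and C12.

## Retrosynthetic reasoning

**26 to 24.** The C11=C13 double bond is removed first, since the methylene lactone would not survive hydride, borane or enolate chemistry. 26 comes from selenoxide 25, made by oxidising 24. The forward step must eliminate toward C13 only.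

**24 to 19.** The ester C–O bond at C9 is cut to give 22 and 23. Acylating after the selenide is in place keeps the isovalerate away from strong base. 22 is traced to 19 by removing selenium from C11 and returning the silyl group to O9.

**19 to 17.** The C10–O bond of the bridge is cut. This single cut opens both oxepanes and uncovers the ten-membered carbocycle. Cutting C5–O instead would call for an anti-Markovnikov C–O bond formation. Forward, O5 must add across C1=C10 at the tertiary carbon.

**17 to 13.** C5–OH and C4–H are removed together as water across an E C4=C5 bond, which forward is a syn, anti-Markovnikov hydration (17 to 15). O9 is then traced through 14 to a ketone conjugated with C1=C10. This leaves 13, in which only C7, C8 and the expendable C11 are stereogenic.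

**13 to 12.** C5–C10 and C1–C4 are reconnected. Two alkenes in a 1,5-relationship in a ten-membered ring are the retron of a bicyclo[2.2.0]hexane cycloreversion. The gain is that the medium ring is never closed by a cyclisation. Forward, strain release must cut these two bonds and not C2–C3.

**12 to 9 and 11.** The cyclobutane C10–C5–C4–C1 is cut across C10–C1 and C5–C4, the retron of an enone–alkene [2+2] photocycloaddition. All fifteen skeletal carbons arrive in this step, with C7 and C8 already set in 9.

**9 to 1, and 11 to 10.** The lactone C12–O8 bond is cut and the oxidation levels are lowered through 7 and 6 to 4. The C8 oxygen of 4 comes from α′-oxidation of 1, and 11 comes from 10 by double-bond isomerisation.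

## Alternatives that were turned down

**Alternative 1:** The ten-membered ring is cut at C2–C3 and traded for the C5–C10 bond of a six-membered ring. Forward, a potassium alkoxide on C5 (KH, 18-crown-6) would trigger an anionic oxy-Cope shift to the cyclodecenone A1.
- For: the shift ends in an enolate and is irreversible; a chair transition state gives E C1=C10; the C5 oxygen needed for the bridge is already present.
- Against: the six-membered substrate needs a vinyl-bearing quaternary C10 next to an isopropenyl-bearing tertiary carbinol, plus the C8/C9 diol and a C7 side arm. After expansion, A1 still needs C5 reduction, the same transannular ether closure, differentiation of O8 from O9, and a lactone built from a two-carbon arm with C13 added.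
- Comparison: A1 is stronger on the reliability of the ring expansion, with no Cope equilibrium and no photochemistry. The chosen route offers all fifteen carbons and the finished lactone ring in one step from two simple partners.

**Alternative 2:** Ring A is cut at C9–C10 and closed onto a preformed ring B. Forward, TMSOTf would ionise a C10 methyl ketal and a tethered silyl enol ether would attack through C9 to give the bridged ketone A2.
- For: the quaternary C10 and the bridge form in a polar step in which oxygen is bound to C10 from the start, so there is no C1-versus-C10 question. C4 and C5 can be set on a simple oxepane, and no medium carbocycle is needed.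
- Against: a seven-membered closure onto a hindered tertiary oxocarbenium ion is demanding. C9 depends on enol ether geometry and facial approach. A2 still needs C8 reduction, lactonisation, methylenation, debenzylation ordered around the methylene lactone, and acylation.
- Comparison: A2 is stronger on regiochemistry at C10. The chosen route is shorter and more convergent because it uses the hidden cyclobutene-plus-carvone symmetry.

**Alternative 3:** The O–C10 bond is cut by imagining oxygen inserted into the C5–C10 ring fusion of a decalin. Forward, Ac2O would acylate a tertiary C5 hydroperoxide on a eudesman-8,12-olide frame, and C10 would migrate from C5 to oxygen (Criegee rearrangement), giving the ketal acetate A3.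
- For: both oxepanes form in one step, C10 migrates with retention, the tertiary C10 is the best migrating group, and the decalin has the natural eudesmane relationship of C10 to C7.
- Against: A3 is at the ketal oxidation level, so the C5 acetoxy group must be reduced off through a bridgehead oxocarbenium ion. The decalin must carry a ring-fusion hydroperoxide, the C9 oxygen and the C4 configuration, and the methylene carbon is still missing.
- Comparison: A3 is stronger on the bridged core, which it makes directly and with C10 secured. The chosen route offers a much shorter approach from cheap materials, with C9 and C4/C5 introduced on the opened ring.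

Key step: step 6

## Route

Assumption: C11 forms as an epimer mixture in step 2 and becomes sp2 in step 14, so both epimers are carried together and drawn as the 11α-methyl epimer; the C9 carbinol of 5 and 6 is drawn β and is erased in step 3.

Step 1
Reactants: 1 (S)-carvone
Product: 4 trans-6-hydroxycarvone [(5R,6R)-6-hydroxy-2-methyl-5-(prop-1-en-2-yl)cyclohex-2-en-1-one], via silyl dienol ether 2 (not isolated), via silyloxy ketone 3 (not isolated)
Conditions: LiN(iPr)2, Me3SiCl, THF, −78 °C; mCPBA, CH2Cl2, −20 °C; 1 M HCl, THF, 0 °C
Reagents that add atoms: mCPBA (3-chloroperoxybenzoic acid), OOC(=O)c1cccc(Cl)c1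
Why: Rubottom oxidation: kinetic deprotonation at the α′ carbon (C8) gives the cross-conjugated silyl enol ether, whose electron-rich double bond is epoxidised in preference to the isopropenyl group and anti to the C7 substituent, so the new C8 oxygen is trans to C11; silyl migration and acid work-up give the ketol.

Step 2
Reactants: 4 trans-6-hydroxycarvone
Product: 6 triol (C8 and C9 hydroxyls on the cyclohexene ring; C7 side chain CH(CH3)CH2OH), via borane adduct 5 (not isolated)
Conditions: 9-BBN (3.3 equiv), THF, 0 °C → rt; 30% H2O2, 3 M NaOH, EtOH, 0 → 40 °C
Reagents that add atoms: hydrogen peroxide, OO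
Why: 9-BBN does two known jobs in one flask, 1,2-reduction of the conjugated ketone and anti-Markovnikov hydroboration of the 1,1-disubstituted alkene, while the trisubstituted ring alkene is left alone; oxidation gives the C12 primary alcohol, and C11 is formed without useful control.

Step 3
Reactants: 6 triol
Product: 7 hydroxy enone alcohol (C9 ketone restored; C8 hydroxyl and C12 primary alcohol free)
Conditions: MnO2 (activated, excess), acetone, rt
Reagents that add atoms: none
Why: MnO2 oxidises only the allylic C9 alcohol, so the enone returns and the C8 and C12 hydroxyls remain for lactonisation.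

Step 4
Reactants: 7 hydroxy enone alcohol
Product: 9 trans-fused α-methyl lactone enone [(3R,3aR,7aR)-3,6-dimethyl-3a,4-dihydro-1-benzofuran-2,7(3H,7aH)-dione], via lactol 8 (not isolated)
Conditions: TEMPO (cat.), PhI(OAc)2, CH2Cl2, rt
Reagents that add atoms: none
Why: Oxoammonium oxidation takes the primary alcohol to the aldehyde, the C8 hydroxyl closes the five-membered lactol, and this is oxidised on to the γ-lactone (oxidative lactonisation of a 1,4-diol); the trans C7/C8 relationship from step 1 becomes the trans ring fusion.

Step 5
Reactants: 10 methylenecyclobutane
Product: 11 1-methylcyclobutene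
Conditions: KOtBu (cat.), DMSO, 70 °C; fractional distillation
Reagents that add atoms: none
Why: Base-catalysed prototropic isomerisation moves the double bond into the ring, where the trisubstituted alkene is favoured at equilibrium; 11 is separated from residual 10 by careful fractionation.

Step 6
Reactants: 9 trans-fused α-methyl lactone enone; 11 1-methylcyclobutene
Product: 12 cis-anti-cis photoadduct (cyclobutane C10–C5–C4–C1 fused to the cyclobutane C1–C2–C3–C4; C14 on C10 and C15 on C4)
Conditions: 11 (10 equiv), CH2Cl2, hν (365 nm), −40 °C
Reagents that add atoms: none
Why: Enone–alkene [2+2] photocycloaddition of the de Mayo–Corey type: excitation of 9 and intersystem crossing give the twisted triplet enone, which adds to 11 stepwise through a triplet 1,4-biradical. After spin inversion the biradical collapses by radical–radical coupling, and this closes the one new ring, the cyclobutane C10–C5–C4–C1, fused to the cyclobutane of 11 as a bicyclo[2.2.0]hexane. The closest known reaction type is the photoaddition of cyclobutenes to cyclohex-2-enones that precedes thermal ring expansion to cyclodeca-1,5-dienes. The selectivity the step needs is head-to-tail regiochemistry, C4 (methyl-bearing) to the β-carbon C5 and C1 to C10; this is the normal sense for an alkyl-substituted donor alkene, and the reverse orientation would have to join the two fully substituted carbons C10 and C4, a crowded biradical that falls apart again instead of closing. Of the four new stereocentres, C1 and C4 are cis because a cyclobutene can only give a cis-fused bicyclo[2.2.0]hexane, and C5 and C10 are cis because closure to a trans-fused bicyclo[4.2.0]octanone is strained. The two outer rings lie anti across the new cyclobutane because the CH2–CH2 unit of 11 approaches away from the six-membered ring. Addition should occur mainly on the α face, away from C11, but this facial ratio is of no consequence because C1, C4, C5 and C10 all become sp2 in step 7. 9 has no second alkene, so the intramolecular [2+2] known for carvone itself is excluded, and a large excess of 11 at low temperature outruns enone dimerisation.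

Step 7
Reactants: 12 cis-anti-cis photoadduct
Product: 13 (1(10)Z,4E)-germacra-1(10),4-dien-9-one 12,8α-olide (11βH)
Conditions: toluene (degassed, dilute), sealed base-washed tube, 190 °C
Reagents that add atoms: none
Why: Thermal cycloreversion of the bicyclo[2.2.0]hexane: homolysis of the strained central C1–C4 bond gives a cyclohexane-1,4-diyl that relaxes to a chair and cleaves C5–C10, so the two bonds made in step 6 become C1=C10 and C4=C5. In the chair diyl C6 should sit equatorial on C5 (E at C4=C5) and C9 axial on C10 (Z at C1=C10), and conjugation of C1=C10 with the C9 ketone holds the product against the [3,3] shift to a divinylcyclohexanone.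

Step 8
Reactants: 13 (1(10)Z,4E)-dienone
Product: 14 9β-hydroxy-(1(10)Z,4E)-germacra-1(10),4-dien-12,8α-olide
Conditions: NaBH4, CeCl3·7H2O, MeOH, −78 °C
Reagents that add atoms: none
Why: Luche 1,2-reduction; the lactone is inert at −78 °C and conjugate reduction is suppressed. Hydride should add to the outer face of the carbonyl in the conformer that turns C9=O away from the C8–O dipole, which places the new hydroxyl β, trans to O8.

Step 9
Reactants: 14 9β-dienol
Product: 15 9β-triethylsilyl ether of 14
Conditions: Et3SiCl, imidazole, DMAP (cat.), DMF, 0 °C → rt
Reagents that add atoms: chlorotriethylsilane, CC[Si](Cl)(CC)CC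
Why: Silylation under amine buffering protects O9, so the later lactone enolate is made in a molecule without an enolisable ester, and it avoids acid that could trigger transannular cyclisation of the diene.

Step 10
Reactants: 15 9β-triethylsilyl ether
Product: 17 5β-hydroxy-4β-methyl (1(10)Z)-cyclodecene lactone with 9β-OSiEt3, via alkylborane 16 (not isolated)
Conditions: 9-BBN, THF, 0 °C → rt; 30% H2O2, aq NaOAc, 0 °C → rt
Reagents that add atoms: hydrogen peroxide, OO
Why: Hydroboration–oxidation, syn and anti-Markovnikov: boron goes to C5 and hydrogen to C4 from the outer face of the strained E alkene in the usual germacrene conformation with C15 β, which sets 5β-OH and 4β-CH3 together; syn addition to an E ring alkene is what gives the cis relation of C15 and O5. The Z alkene beside the silyloxy group is hindered and less strained and should react more slowly, and buffered peroxide spares the lactone and silyl ether.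

Step 11
Reactants: 17 C5 alcohol
Product: 19 5β,10β-epoxy bridged ether (11-oxabicyclo[4.4.1]undecane lactone with 9β-OSiEt3), via organomercurial 18 (not isolated)
Conditions: Hg(OCOCF3)2, NaHCO3, THF, −20 °C; nBu3SnH, 0 °C
Reagents that add atoms: none
Why: Transannular alkoxymercuration–demercuration: divalent mercury activates the only remaining alkene and O5 attacks the tertiary carbon C10 (Markovnikov) from inside the ring, anti to mercury on C1, closing both oxepanes at once. The bicyclo[4.4.1] frame admits only the bridge with both bridgehead substituents outside, so C10 follows from C5 (O β, C14 α); the tin hydride removes mercury from C1 under neutral conditions.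

Step 12
Reactants: 19 bridged ether
Product: 22 11-phenylseleno 9β-hydroxy bridged lactone, via lithium enolate 20 (not isolated), via silyl selenide 21 (not isolated)
Conditions: LiN(iPr)2, THF, −78 °C; PhSeCl, −78 °C; HF·pyridine, THF, 0 °C → rt
Reagents that add atoms: benzeneselenenyl chloride, Cl[Se]c1ccccc1
Why: α-Selenenylation of the lactone enolate; C11 is the only acidic position once O9 is silylated, and selenium should enter trans to H-7 as is usual for trans-fused lactones. Mildly acidic HF·pyridine then frees O9 in the same flask without touching the selenide or lactone.

Step 13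
Reactants: 22 hydroxy selenide; 23 isovaleryl chloride
Product: 24 11-phenylseleno 9β-isovalerate
Conditions: pyridine, DMAP (cat.), CH2Cl2, 0 °C → rt
Reagents that add atoms: none
Why: Acylation of the hindered secondary C9 alcohol with the acid chloride under nucleophilic catalysis; C9 keeps its configuration, and the selenide keeps the methylene lactone masked from the amine.

Step 14
Reactants: 24 ester selenide
Product: 26 CNP0274454.1, via selenoxide 25 (not isolated)
Conditions: 30% H2O2, THF, 0 °C → rt
Reagents that add atoms: none
Why: Oxidation to the selenoxide and syn elimination at or below room temperature; with selenium trans to H-7 only the C13 hydrogens are syn, so the exocyclic methylene forms and C11 loses its stereocentre.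

## Compound list

1 | (S)-carvone | CC(=C)[C@H]1CC=C(C)C(=O)C1 | starting material
2 | trimethylsilyl dienol ether of 1 (C9 silyloxy; C8=C9 and C5=C10) | CC(=C)[C@H]1CC=C(C)C(O[Si](C)(C)C)=C1 | intermediate
3 | trans-6-(trimethylsilyloxy)carvone | CC(=C)[C@H]1CC=C(C)C(=O)[C@@H]1O[Si](C)(C)C | intermediate
4 | trans-6-hydroxycarvone | CC(=C)[C@H]1CC=C(C)C(=O)[C@@H]1O | intermediate
5 | borane adduct (C12 on 9-BBN boron; O9 as 9-BBN borinate; O8 drawn free) | C(B1C2CCCC1CCC2)[C@H](C)[C@H]1CC=C(C)[C@@H](OB2C3CCCC2CCC3)[C@@H]1O | intermediate
6 | triol (8α-OH, 9β-OH, C12 primary alcohol) | OC[C@H](C)[C@H]1CC=C(C)[C@@H](O)[C@@H]1O | intermediate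
7 | hydroxy enone alcohol (C9 ketone, 8α-OH, C12 primary alcohol) | OC[C@H](C)[C@H]1CC=C(C)C(=O)[C@@H]1O | intermediate
8 | lactol (anomeric mixture at C12) | OC1[C@H](C)[C@H]2CC=C(C)C(=O)[C@@H]2O1 | intermediate
9 | trans-fused α-methyl lactone enone | O=C1[C@H](C)[C@H]2CC=C(C)C(=O)[C@@H]2O1 | intermediate
10 | methylenecyclobutane | C=C1CCC1 | starting material
11 | 1-methylcyclobutene | CC1=CCC1 | intermediate
12 | cis-anti-cis photoadduct | O=C1[C@H](C)[C@H]2C[C@@H]3[C@@]4(C)CC[C@H]4[C@]3(C)C(=O)[C@@H]2O1 | intermediate
13 | (1(10)Z,4E)-germacra-1(10),4-dien-9-one 12,8α-olide | O=C1[C@H](C)[C@H]2C/C=C(C)/CC/C=C(C)\C(=O)[C@@H]2O1 | intermediate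
14 | 9β-hydroxy dienolide | O=C1[C@H](C)[C@H]2C/C=C(C)/CC/C=C(C)\[C@@H](O)[C@@H]2O1 | intermediate
15 | 9β-triethylsilyloxy dienolide | O=C1[C@H](C)[C@H]2C/C=C(C)/CC/C=C(C)\[C@@H](O[Si](CC)(CC)CC)[C@@H]2O1 | intermediate
16 | C5 B-alkyl-9-BBN (4β-CH3, boron β on C5) | O=C1[C@H](C)[C@H]2C[C@@H](B3C4CCCC3CCC4)[C@@H](C)CC/C=C(C)\[C@@H](O[Si](CC)(CC)CC)[C@@H]2O1 | intermediate
17 | 5β-hydroxy-4β-methyl (1(10)Z)-cyclodecene lactone with 9β-OSiEt3 | O=C1[C@H](C)[C@H]2C[C@@H](O)[C@@H](C)CC/C=C(C)\[C@@H](O[Si](CC)(CC)CC)[C@@H]2O1 | intermediate
18 | 1α-(trifluoroacetoxymercurio) bridged ether | C[C@H]1C(=O)O[C@@H]2[C@@H]1C[C@H]1O[C@](C)([C@@H]([Hg]OC(=O)C(F)(F)F)CC[C@@H]1C)[C@H]2O[Si](CC)(CC)CC | intermediate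
19 | 5β,10β-epoxy bridged lactone with 9β-OSiEt3 and 11α-methyl | C[C@H]1C(=O)O[C@@H]2[C@@H]1C[C@H]1O[C@](C)(CCC[C@@H]1C)[C@H]2O[Si](CC)(CC)CC | intermediate
20 | lithium enolate of 19 (C11=C12) | CC1=C(O[Li])O[C@@H]2[C@@H]1C[C@H]1O[C@](C)(CCC[C@@H]1C)[C@H]2O[Si](CC)(CC)CC | intermediate
21 | 11β-phenylseleno 9β-OSiEt3 lactone | C[C@@]1([Se]c3ccccc3)C(=O)O[C@@H]2[C@@H]1C[C@H]1O[C@](C)(CCC[C@@H]1C)[C@H]2O[Si](CC)(CC)CC | intermediate
22 | 11β-phenylseleno 9β-hydroxy lactone | C[C@@]1([Se]c3ccccc3)C(=O)O[C@@H]2[C@@H]1C[C@H]1O[C@](C)(CCC[C@@H]1C)[C@H]2O | intermediate
23 | isovaleryl chloride | CC(C)CC(Cl)=O | starting material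
24 | 11β-phenylseleno 9β-isovalerate | C[C@@]1([Se]c3ccccc3)C(=O)O[C@@H]2[C@@H]1C[C@H]1O[C@](C)(CCC[C@@H]1C)[C@H]2OC(=O)CC(C)C | intermediate
25 | selenoxide of 24 (mixture at selenium) | C[C@@]1([Se](=O)c3ccccc3)C(=O)O[C@@H]2[C@@H]1C[C@H]1O[C@](C)(CCC[C@@H]1C)[C@H]2OC(=O)CC(C)C | intermediate
26 | CNP0274454.1 | C=C1C(=O)O[C@@H]2[C@@H]1C[C@H]1O[C@](C)(CCC[C@@H]1C)[C@H]2OC(=O)CC(C)C | target

## Step count and least certain steps

Total step count: 14. Longest linear sequence: 13 steps (steps 1–4 and 6–14 from 1); step 5 is a one-step branch.

**Step 6 (key step).** The likeliest failure is inefficient capture of the triplet enone. The alkene is volatile, and the excited α-acyloxy enone can also lose its C8–O bond or decay by other routes. Some head-to-head addition is also possible.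
Fallback: the lactone is closed after the photochemistry. It sets out from 7, which has a free α′-hydroxyl and no acyloxy leaving group. Irradiation of 7 with 11 under the same conditions should give the diol photoadduct F1. Oxidative lactonisation of F1 with TEMPO and PhI(OAc)2, as in step 4, returns to the route at 12.

**Step 7.** The likeliest failure is drift of the cycloreversion toward the six-membered isomer. This can happen by cleavage of C2–C3 in the diyl or by a [3,3] shift of 13. High temperature favours the divinylcyclohexanone entropically, and alkene geometry may also be mixed.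
Fallback: the ten-membered ring is reached from 12 in two stages. The thermolysis is run to the cis-divinylcyclohexanone lactone F2. F2 is then re-equilibrated at room temperature by a PdCl2(PhCN)2-catalysed Cope rearrangement. At that temperature the entropy term is small and enone conjugation should favour the ring-expanded isomer, returning to the route at 13.

**Step 8.** The likeliest failure is poor facial selectivity at C9, because the reacting conformer of a flexible ten-membered enone is not certain.
Fallback: inversion in place of re-reduction. It sets out from 13, whose reduction would then give the 9α-epimer F3. Mitsunobu reaction of F3 with 4-nitrobenzoic acid, PPh3 and DIAD gives the 9β-(4-nitrobenzoate) F4. Transesterification with NaN3 in methanol, which leaves the lactone alone, returns to the route at 14.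

**Step 10.** The likeliest failure is attack of the borane on the other face of C4=C5. This would follow from a populated conformer with C15 α and would set C4 and C5 together in the wrong sense. Slow reaction that lets the Z alkene compete is a lesser risk.
Fallback: reagent control in place of substrate control. It sets out from 15 and uses monoisopinocampheylborane made from (−)-α-pinene. Its known sense on E and trisubstituted alkenes corresponds to the 5R carbinol. This gives the C5 alkyl(isopinocampheyl)borane F5, and buffered peroxide oxidation returns to the route at 17.

**Step 11.** The likeliest failures are closure at C1 instead of C10, which gives a six-membered ether against the Markovnikov preference, and reversal of the alkoxymercuration during reduction.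
Fallback: a halonium route. It sets out from 17. Iodoetherification with NIS in CH2Cl2 at −20 °C is reversible until the productive anti closure at C10 and should give the 1α-iodo bridged ether F6. Radical deiodination with nBu3SnH and AIBN in toluene at 80 °C returns to the route at 19.

## Further compounds

F1 | step 6 | diol photoadduct (cis-anti-cis tricycle of 12 with free 8α-hydroxyl and C12 primary alcohol) | OC[C@H](C)[C@H]1C[C@@H]2[C@@]3(C)CC[C@H]3[C@]2(C)C(=O)[C@@H]1O
F2 | step 7 | cis-divinylcyclohexanone lactone (10-methyl-10-vinyl, 5-isopropenyl, C9 ketone) | O=C1[C@H](C)[C@H]2C[C@H](C(C)=C)[C@](C)(C=C)C(=O)[C@@H]2O1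
F3 | step 8 | 9α-hydroxy epimer of 14 | O=C1[C@H](C)[C@H]2C/C=C(C)/CC/C=C(C)\[C@H](O)[C@@H]2O1
F4 | step 8 | 9β-(4-nitrobenzoate) of 14 | O=C1[C@H](C)[C@H]2C/C=C(C)/CC/C=C(C)\[C@@H](OC(=O)c3ccc(cc3)[N+](=O)[O-])[C@@H]2O1
F5 | step 10 | C5 alkyl(isopinocampheyl)borane from 15 | O=C1[C@H](C)[C@H]2C[C@@H](B[C@H]3C[C@H]4C[C@@H]([C@@H]3C)C4(C)C)[C@@H](C)CC/C=C(C)\[C@@H](O[Si](CC)(CC)CC)[C@@H]2O1
F6 | step 11 | 1α-iodo bridged ether with 9β-OSiEt3 | C[C@H]1C(=O)O[C@@H]2[C@@H]1C[C@H]1O[C@](C)([C@@H](I)CC[C@@H]1C)[C@H]2O[Si](CC)(CC)CC
A1 | alternative 1 | (E)-cyclodec-1(10)-en-5-one with 8,9-acetonide, C7 2-(tert-butyldimethylsilyloxy)ethyl arm and C4 methyl | CC1(C)O[C@@H]2[C@@H](CCO[Si](C)(C)C(C)(C)C)CC(=O)[C@@H](C)CC/C=C(\C)[C@H]2O1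
A2 | alternative 2 | bridged C8 ketone of the 11-oxabicyclo[4.4.1]undecane with 9-O-benzyl and C7 CH2CO2Me arm | COC(=O)C[C@H]1C[C@H]2O[C@](C)(CCC[C@@H]2C)[C@@H](OCc3ccccc3)C1=O
A3 | alternative 3 | C5-acetoxy bridged ketal lactone with 9-isovalerate | C1C(=O)O[C@@H]2[C@@H]1C[C@@]1(OC(C)=O)O[C@](C)(CCC[C@@H]1C)[C@H]2OC(=O)CC(C)C
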